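## Retrosynthetic overview

1. Ring and stereocentre: the cyclohexene ring and its C6 stereocentre are bought intact as (S)-α-ionone 1; no ring is formed or opened, and C6 is never deprotonated or ionised.
2. C9–C10: vinyl Grignard reagent 2 adds to the ketone of 1 to give carbinol 3.
3. Key bond C3=O: anodic, N-oxyl-mediated allylic C–H oxygenation of 3 with t-BuOOH 4 (peroxide 5, then enone 6), done at the carbinol stage so that no diketone has to be differentiated later.
4. C11–P and the partner: PPh3·HBr 7 converts 6 into C15 phosphonium salt 8; C10 dialdehyde 9 and methanol 10 give aldehyde ester 11.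
5. C11=C12: Wittig union of 8 with 11 (ylide 12, 11Z isomer 13) completes the hexaene of target 14.

Assumption: (S)-(−)-α-ionone (≥98% ee) and the all-E C10 dialdehyde are taken as catalogue items. Positions in the text use carotenoid numbering (ring C1–C6, chain C7–C15 then C15'–C12'); the compound list gives systematic names.

## Route

Step 1
Reactants: 1 (S)-α-ionone; 2 vinylmagnesium bromide
Product: 3 (1E)-3-methyl-1-[(1S)-2,6,6-trimethylcyclohex-2-en-1-yl]penta-1,4-dien-3-ol (both carbinol epimers)
Conditions: 2 (1.3 equiv), THF, −20 to 0 °C, 1 h; then H2O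
Reagents that add atoms: vinylmagnesium bromide, C=C[Mg]Br
Why: 1,2-Grignard addition to the enone carbonyl (the classical vinyl-ionol synthesis) builds C9–C10 at low temperature without touching the bought C6 stereocentre, and the new carbinol centre, formed as both epimers, is erased in step 3.

Step 2
Reactants: 3 carbinol from step 1; 4 tert-butyl hydroperoxide
Product: 6 (4S)-4-[(1E)-3-hydroxy-3-methylpenta-1,4-dien-1-yl]-3,5,5-trimethylcyclohex-2-en-1-one, via allylic tert-butyl peroxide 5 (not isolated)
Conditions: 4 (1.5 equiv), N-hydroxytetrachlorophthalimide (20 mol%), pyridine (2 equiv), LiBF4 (0.1 M), acetone, reticulated vitreous carbon anode and cathode, undivided cell, constant current 10 mA per mmol (about 3 F/mol), rt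
Reagents that add atoms: tert-butyl hydroperoxide, CC(C)(C)OO
Why: Proposed new method: the anodically generated tetrachlorophthalimide-N-oxyl should abstract the unhindered secondary allylic C3–H in preference to the doubly allylic but buried C6–H (flanked by the gem-dimethyl carbon and the C5 methyl, with its σ-bond held near the nodal plane of the C7=C8 π-bond by allylic strain), the ring allyl radical is capped by t-BuOO• at its less hindered terminus C3 to give 5, and pyridine-promoted Kornblum–DeLaMare-type loss of t-BuOH forms the C3=O bond with C6 and the carbinol untouched; the closest known reaction type is the N-hydroxyphthalimide-mediated electrochemical allylic C–H oxidation of terpene olefins (for example valencene to nootkatone), which has not been shown on a free tertiary bis-allylic carbinol triene carrying a doubly allylic stereogenic C–H.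

Step 3
Reactants: 6 oxo carbinol from step 2; 7 triphenylphosphine hydrobromide
Product: 8 [(2E,4E)-3-methyl-5-[(1S)-2,6,6-trimethyl-4-oxocyclohex-2-en-1-yl]penta-2,4-dien-1-yl]triphenylphosphonium bromide
Conditions: 7 (1.05 equiv), MeOH, 0 °C to rt, 16 h; crystallise (acetone/EtOAc) to the 2E,4E salt
Reagents that add atoms: triphenylphosphine hydrobromide, [Br-].c1ccc(cc1)[PH+](c1ccccc1)c1ccccc1
Why: Acid ionises the tertiary bis-allylic carbinol to a pentadienyl cation that PPh3 captures at the unhindered terminus C11 (SN1' allylic transposition, the standard C15 Wittig-salt formation), which sets the conjugated 7E,9E diene, destroys the carbinol centre and, being base-free, leaves C6 intact (any E1 by-product is achiral and non-ionic, so it costs yield but not enantiopurity).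

Step 4
Reactants: 9 (2E,4E,6E)-2,7-dimethylocta-2,4,6-trienedial; 10 methanol
Product: 11 methyl (2E,4E,6E)-2,7-dimethyl-8-oxoocta-2,4,6-trienoate
Conditions: 10 (5 equiv), 1,4-dimethyl-1,2,4-triazolium iodide (5 mol%), DBU (1.1 equiv), 3,3',5,5'-tetra-tert-butyldiphenoquinone (1.0 equiv), THF, rt, 2 h; chromatography (9 recovered)
Reagents that add atoms: methanol, CO
Why: N-heterocyclic-carbene-catalysed oxidative esterification, in which the Breslow intermediate of one formyl group is oxidised by the diphenoquinone to an acyl azolium that methanol cleaves to the ester, with the single equivalent of oxidant and the lower electrophilicity of the ester aldehyde holding the symmetric dialdehyde at the mono-ester and all E geometry kept.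

Step 5
Reactants: 8 C15 phosphonium bromide; 11 C10 aldehyde ester
Product: 14 methyl (2E,4E,6E,8E,10E,12E)-2,7,11-trimethyl-13-[(1S)-2,6,6-trimethyl-4-oxocyclohex-2-en-1-yl]trideca-2,4,6,8,10,12-hexaenoate (target), via phosphorus ylide 12 (not isolated), via 11Z isomer 13 (not isolated)
Conditions: NaN(SiMe3)2 (1.0 equiv), THF, −78 °C, 20 min; 11 (1.05 equiv), −78 to 0 °C, 1 h; pH 7 buffer; crude in heptane, 85 °C, 4 h; crystallise
Reagents that add atoms: none
Why: Wittig olefination in which one equivalent of amide base removes only the far more acidic P–CH2 proton at −78 °C (no free base remains to epimerise the γ-enone C6–H), the semi-stabilised ylide attacks the aldehyde and not the ester or the hindered ring enone, and the sterically hindered 11Z olefin formed alongside relaxes thermally to the all-E hexaene.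

## Compound list

1 | (S)-α-ionone, (3E)-4-[(1S)-2,6,6-trimethylcyclohex-2-en-1-yl]but-3-en-2-one | CC(=O)/C=C/[C@@H]1C(C)=CCCC1(C)C | starting material
2 | vinylmagnesium bromide | C=C[Mg]Br | starting material
3 | (1E)-3-methyl-1-[(1S)-2,6,6-trimethylcyclohex-2-en-1-yl]penta-1,4-dien-3-ol (carbinol epimers) | C=CC(C)(O)/C=C/[C@@H]1C(C)=CCCC1(C)C | intermediate
4 | tert-butyl hydroperoxide | CC(C)(C)OO | starting material
5 | (1E)-1-[(1S)-4-(tert-butylperoxy)-2,6,6-trimethylcyclohex-2-en-1-yl]-3-methylpenta-1,4-dien-3-ol (epimers at the peroxide and carbinol carbons) | C=CC(C)(O)/C=C/[C@@H]1C(C)=CC(OOC(C)(C)C)CC1(C)C | intermediate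
6 | (4S)-4-[(1E)-3-hydroxy-3-methylpenta-1,4-dien-1-yl]-3,5,5-trimethylcyclohex-2-en-1-one (carbinol epimers) | C=CC(C)(O)/C=C/[C@@H]1C(C)=CC(=O)CC1(C)C | intermediate
7 | triphenylphosphine hydrobromide | [Br-].c1ccc(cc1)[PH+](c1ccccc1)c1ccccc1 | starting material
8 | [(2E,4E)-3-methyl-5-[(1S)-2,6,6-trimethyl-4-oxocyclohex-2-en-1-yl]penta-2,4-dien-1-yl]triphenylphosphonium bromide | [Br-].c1ccccc1[P+](c1ccccc1)(c1ccccc1)C/C=C(C)/C=C/[C@@H]1C(C)=CC(=O)CC1(C)C | intermediate
9 | (2E,4E,6E)-2,7-dimethylocta-2,4,6-trienedial | O=C/C(C)=C/C=C/C=C(C)/C=O | starting material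
10 | methanol | CO | starting material
11 | methyl (2E,4E,6E)-2,7-dimethyl-8-oxoocta-2,4,6-trienoate | COC(=O)/C(C)=C/C=C/C=C(C)/C=O | intermediate
12 | (4S)-3,5,5-trimethyl-4-[(1E,3E)-3-methyl-5-(triphenyl-λ5-phosphanylidene)penta-1,3-dien-1-yl]cyclohex-2-en-1-one | c1ccccc1P(c1ccccc1)(c1ccccc1)=C/C=C(C)/C=C/[C@@H]1C(C)=CC(=O)CC1(C)C | intermediate
13 | methyl (2E,4E,6E,8Z,10E,12E)-2,7,11-trimethyl-13-[(1S)-2,6,6-trimethyl-4-oxocyclohex-2-en-1-yl]trideca-2,4,6,8,10,12-hexaenoate (11Z in carotenoid numbering) | COC(=O)/C(C)=C/C=C/C=C(C)/C=C\C=C(C)\C=C\[C@@H]1C(C)=CC(=O)CC1(C)C | intermediate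
14 | methyl (2E,4E,6E,8E,10E,12E)-2,7,11-trimethyl-13-[(1S)-2,6,6-trimethyl-4-oxocyclohex-2-en-1-yl]trideca-2,4,6,8,10,12-hexaenoate | COC(=O)/C(C)=C/C=C/C=C(C)/C=C/C=C(C)/C=C/[C@@H]1C(C)=CC(=O)CC1(C)C | target

## Step count and risks

Total step count: 5 (steps 1, 2, 3 and 5 on the chiral line, step 4 for the C10 partner). Longest linear sequence: 4 steps (1 → 3 → 6 → 8 → 14). The three steps most likely to fail are step 2, step 3 and step 5.

Step 2 (the proposed new oxidation) may fail through abstraction of C6–H, peroxyl attack on the vinyl group or loss of the tertiary carbinol. The fallback inverts the order and uses known chemistry. Setting out from 1, t-BuOOH with CrO3 (5 mol%) in CH2Cl2 at rt performs the documented allylic oxidation of α-ionone, with C6 untouched, to (S)-3-oxo-α-ionone F1. CH2=CHMgBr premixed with CeCl3 in THF at −78 °C then adds to the unhindered side-chain methyl ketone in preference to the hindered, isophorone-type ring carbonyl (the same preference that hydride reagents show). This returns to the route at 6.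

Step 3 may fail if the pentadienyl cation loses the γ-enone C6–H (megastigmatrienone-type E1 elimination) faster than PPh3 captures it. The fallback avoids a free cation in the presence of acid. Setting out from 6, PBr3 with pyridine in Et2O at −20 °C delivers bromide with SN2' transposition to the primary dienyl bromide F2. Neutral quaternisation with PPh3 in EtOAc at rt then rejoins the route at 8.

Step 5 may fail if the ylide or traces of base epimerise C6 (the γ-position of the ring enone) or move the ring double bond into conjugation. The fallback masks the ketone as its allylic alcohol for the olefination. Setting out from 8, NaBH4 with CeCl3 in MeOH at −20 °C (Luche 1,2-reduction) gives the 3-hydroxy phosphonium bromide F3, which has no acidic γ-hydrogen. NaN(SiMe3)2 in THF at −78 °C converts it into the 3-hydroxy ylide F4, which reacts with 11 to give the 11Z hydroxy ester F5 together with its E isomer. Heating in heptane converges the mixture on the all-E 3-hydroxy hexaenoate F6. MnO2 in CH2Cl2 at rt finally reoxidises the ring allylic alcohol under neutral conditions and comes back to the route at 14.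

Further compounds
F1 | step 2 | (4S)-3,5,5-trimethyl-4-[(1E)-3-oxobut-1-en-1-yl]cyclohex-2-en-1-one | CC(=O)/C=C/[C@@H]1C(C)=CC(=O)CC1(C)C
F2 | step 3 | (4S)-4-[(1E,3E)-5-bromo-3-methylpenta-1,3-dien-1-yl]-3,5,5-trimethylcyclohex-2-en-1-one | BrC/C=C(C)/C=C/[C@@H]1C(C)=CC(=O)CC1(C)C
F3 | step 5 | [(2E,4E)-5-[(1S)-4-hydroxy-2,6,6-trimethylcyclohex-2-en-1-yl]-3-methylpenta-2,4-dien-1-yl]triphenylphosphonium bromide (carbinol epimers) | [Br-].c1ccccc1[P+](c1ccccc1)(c1ccccc1)C/C=C(C)/C=C/[C@@H]1C(C)=CC(O)CC1(C)C
F4 | step 5 | (4S)-3,5,5-trimethyl-4-[(1E,3E)-3-methyl-5-(triphenyl-λ5-phosphanylidene)penta-1,3-dien-1-yl]cyclohex-2-en-1-ol (carbinol epimers) | c1ccccc1P(c1ccccc1)(c1ccccc1)=C/C=C(C)/C=C/[C@@H]1C(C)=CC(O)CC1(C)C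
F5 | step 5 | methyl (2E,4E,6E,8Z,10E,12E)-13-[(1S)-4-hydroxy-2,6,6-trimethylcyclohex-2-en-1-yl]-2,7,11-trimethyltrideca-2,4,6,8,10,12-hexaenoate (carbinol epimers) | COC(=O)/C(C)=C/C=C/C=C(C)/C=C\C=C(C)\C=C\[C@@H]1C(C)=CC(O)CC1(C)C
F6 | step 5 | methyl (2E,4E,6E,8E,10E,12E)-13-[(1S)-4-hydroxy-2,6,6-trimethylcyclohex-2-en-1-yl]-2,7,11-trimethyltrideca-2,4,6,8,10,12-hexaenoate (carbinol epimers) | COC(=O)/C(C)=C/C=C/C=C(C)/C=C/C=C(C)/C=C/[C@@H]1C(C)=CC(O)CC1(C)C
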